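## Structural features

The target is a spiro compound in which a 2,3,4-trimethoxybenzo-fused seven-membered carbocycle (ring B: C5, C6H2, C7H(CH3), C8H(CH3), C9H(OAc), closed by the arene carbons C9a and C4a) shares C5 with a 3',5'-dimethoxycyclohexa-2',5'-dien-4'-one (ring C). C5 is quaternary and is bonded to C4a (next to the C4 methoxy group), to C6 and to the two vinylic CH carbons C2' and C6'; because ring C has a mirror plane through C5 and C4', C5 is not a stereocentre. The stereocentres C7 (R), C8 (S) and C9 (R) are contiguous: the two methyl groups are trans, and the C8 methyl and C9 acetoxy groups are also trans, which is a syn relationship when the chain C7–C8–C9–C9a is drawn open. Fragile groups are the cross-conjugated α-methoxy dienone (conjugate addition, reduction, acid-induced dienone–phenol rearrangement), the secondary benzylic acetate at C9, which lies para to the C3 methoxy group and can ionise or eliminate, and the electron-rich arene. The real difficulty is the congested spiro carbon, which must be joined to a doubly ortho-substituted arene position and to C6 inside a seven-membered ring without disturbing the adjacent stereotriad. The key step exploits the fact that C5 is C4 of a 2,6-dimethoxycyclohexadienone. It therefore maps onto the free carbonyl carbon of the monoketal of 2,6-dimethoxybenzoquinone, which can accept C4a as an aryl nucleophile and then, after ionisation of the carbinol, C6 as an allylsilane terminus, while the ketal carbon becomes C4'.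

## Logic of the disconnections

**18 ⇒ 17 ⇒ 16.** The acetyl C–O bond and then the O–Si bond are cut. An ester at C9 cannot survive the organolithium and Lewis acid of the key step, so the C9 oxygen is carried as a silyl ether. The gain is small but necessary. The forward steps must remove silicon and acylate without ionising the benzylic C9–O bond and without leaving a free alkoxide next to ring C.

**16 ⇒ 15.** The C7–H bond and one C–H bond of the C7 methyl group are removed, giving the exocyclic alkene. This is the alkene that an allylsilane ring closure leaves behind, and it removes the C7 stereocentre, so that only C8 and C9 remain. The forward reduction must deliver hydrogen to C7 so that the methyl groups are trans, and it must spare the dienone.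

**15 ⇒ 9 + 11 (key disconnection).** The bonds C4a–C5 and C5–C6 are cut. Both end at the carbon that is the carbonyl carbon of 11. Ring B and the spiro centre disappear, leaving an aryl bromide with an open chain and a symmetrical, achiral six-membered ring; no stereocentre has to be made. The forward step demands that 12 adds 1,2 to 11 despite its two ortho substituents, that 13 ionises at C5 only, and that the cation is captured at C5 by the allylsilane faster than by anything else. The tert-butyldimethylsilyl ether is kept on purpose: it can be put on a hindered carbinol and removed with buffered fluoride, and lithiation in ether at −78 °C avoids silyl migration. A bulkier silyl group would be needed only if migration intruded.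

**11 ⇒ 10.** One C–O bond at the ketal carbon is cut. The forward reaction is oxidative dearomatisation of 10 in the alcohol that supplies the second ketal oxygen; 10 is commercial and symmetrical, so there is no regiochemical demand.

**9 ⇒ 7.** The C7=CH2 and C7–CH2Si bonds are traced back to an ester carbonyl. A 2-substituted allylsilane is the product of double addition of a silylmethyl organometallic to an ester followed by elimination of one silanol. The gain is a return to aldol-type material. The forward step must add twice without enolising C8 and eliminate without protodesilylation.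

**7 ⇒ 6 ⇒ 5.** The O–Si bond and the acyl–N bond are cut. The imide is not a substrate for double addition and a free hydroxyl would quench the organometallics. The forward removal of the auxiliary must avoid retro-aldol cleavage.

**5 ⇒ 1 + 2.** The C8–C9 bond is cut (aldol retron), giving two commercial compounds and setting C8 and C9 together. Note on configuration: the trans C8/C9 relationship on ring B corresponds to a syn aldol, (2R,3R) in 5. The Z-enolate 3 of the R-configured 2 is therefore required; an anti aldol would lead to the C9 epimer.

## Other disconnections considered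

**Alternative 1:** The cut removes the two methyl groups (C7–CH3 and C8–CH3) and leads to the benzosuberenone A2, dimethyl 2,3,4-trimethoxy-9-oxo-6,9-dihydro-5H-benzo[7]annulene-5,5-dicarboxylate. In the forward sense a copper-catalysed enantioselective conjugate addition of a methyl nucleophile (chiral ferrocenyl diphosphine ligand) to C7 of A2, followed by methylation at C8 in the same flask, would give the trans-dimethyl ketone A1, dimethyl (7R,8S)-2,3,4-trimethoxy-7,8-dimethyl-9-oxo-6,7,8,9-tetrahydro-5H-benzo[7]annulene-5,5-dicarboxylate.
- In its favour: C7 would be set by the catalyst and C8 by its neighbour in one operation; ring B is already closed; the quaternary C5 blocks enolisation on the far side; and C8, being α to the ketone, can equilibrate towards the wanted trans isomer.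
- Against it here: A1 is far from the target. C9 is a ketone that would need a substrate-controlled reduction to the 9R alcohol, and the two ester groups at C5 would have to be built into the two methoxy-enone arms of ring C, a multistep annulation with no short solution. A seven-membered aryl enone is also a less favourable substrate for this catalysis than a simple cycloalkenone.
- Comparison: on C7 this alternative is the better plan, since it uses reagent control where the chosen route relies on a late substrate-controlled reduction of 15. On C8 the two are equal. On C9 the chosen route is stronger (aldol against ketone reduction). Mechanistically the key step of the alternative rests on established chemistry and is safer than step 6, but it closes no ring and leaves ring C unsolved, so the step count to 18 would clearly exceed nine.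

**Alternative 2:** The cut opens ring C at C5–C6' and C2'=C3', giving the aldehyde A4, (7R,8R)-2,3,4-trimethoxy-7,8-dimethyl-6,7,8,9-tetrahydro-5H-benzo[7]annulene-5-carbaldehyde, and the enone A5, 1,3,4-trimethoxybut-3-en-2-one. In the forward sense an amidine base would make C5 of A4 nucleophilic; it would add to the β-carbon of A5 with loss of methanol, and the CH2 group of the former A5 would then condense with the aldehyde carbon to close ring C, giving the 9-deoxy spirodienone A3.
- In its favour: a Robinson-type spiroannulation would deliver ring C with its full oxygen pattern from a small reagent, without organolithium or Lewis acid, and the quaternary carbon would form from an enolate whose configuration does not matter.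
- Against it here: the nucleophile is a tertiary benzylic enolate flanked by the C4 methoxy group, so the addition–elimination is sterically demanding and self-condensation of A5 could compete. A4 already contains ring B and both methyl stereocentres and would need its own multistep asymmetric synthesis. A3 lacks the C9 oxygen, which would have to come from a late benzylic C–H oxidation with 9R selectivity beside a dienone and an oxidisable arene.
- Comparison: for the formation of ring C alone this alternative is the equal of the chosen plan or better, because it uses an established annulation type where the chosen plan proposes a new cationic cascade. Structurally it forms only ring C and leaves ring B, C7, C8 and the oxidation of C9 to other steps, whereas step 6 assembles ring B and the spiro centre with the C9 oxygen in place. The overall step count would be higher.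

**Alternative 3:** The cut is at C9–C9a and C5–C4a, taking ring B apart at both arene bonds into the β-ketoester A7, allyl (2S,3R)-2,3-dimethyl-5-oxocyclopentane-1-carboxylate, and the aryne precursor A8, 3,4,5-trimethoxy-2-(trimethylsilyl)phenyl trifluoromethanesulfonate. In the forward sense a fluoride source would release the aryne A9 (1,2-didehydro-3,4,5-trimethoxybenzene) from A8; A9 would insert into the C(=O)–CH bond of A7 (acyl-alkylation) and expand the five-membered ring to the benzosuberone A6, allyl (7R,8S)-2,3,4-trimethoxy-7,8-dimethyl-5-oxo-6,7,8,9-tetrahydro-5H-benzo[7]annulene-9-carboxylate, as C9 epimers.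
- In its favour: it is highly convergent, forming both aryl–carbon bonds and ring B in one step; the trans-dimethyl pair is carried in on a small ring where it is easy to set; and the methoxy group next to the aryne bond should direct the carbon nucleophile to the distal carbon, so that the acyl group ends at C4a as required.
- Against it here: the functional groups of A6 do not match the target. C9 carries a carboxylate where an acetoxy group is needed, and a carbon-to-oxygen exchange with control of configuration is long and uncertain. The configuration at C9 is not controlled. C5 is a ketone that still has to become the spiro carbon with all of ring C attached.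
- Comparison: as a way of making ring B this alternative is the equal of the chosen plan or better, both in convergence and in precedent for its reaction type. It sets neither C9 nor the spiro centre, however, so the work after its key step would be much longer than the three steps that follow step 6, and the chosen plan keeps the advantage of taking C8 and C9 together from one aldol reaction.

Key step: step 6

Remarks on the chemistry:
- Locants follow benzo[7]annulene numbering (C1–C4 arene, C4a, C5 spiro, C6–C9, C9a), with primed locants for ring C (C1' = C5).
- Compound 2 and Me3SiCH2MgCl (ether solution) are taken as purchased.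

## Route

Step 1
Reactants: 1 2-bromo-3,4,5-trimethoxybenzaldehyde; 2 (R)-4-benzyl-3-propanoyl-1,3-oxazolidin-2-one
Product: 5 (R)-4-benzyl-3-[(2R,3R)-3-(2-bromo-3,4,5-trimethoxyphenyl)-3-hydroxy-2-methylpropanoyl]-1,3-oxazolidin-2-one, via Z-boron enolate 3 (not isolated), via boron aldolate 4 (not isolated)
Conditions: 2, Bu2BOTf, iPr2NEt, CH2Cl2, 0 °C; 1, −78 → 0 °C; pH 7 buffer, MeOH, 30% H2O2, 0 °C
Reagents that add atoms: none
Why: Evans syn aldol reaction: soft enolisation gives the Z-boron enolate 3, which reacts through a closed Zimmerman–Traxler chair with the auxiliary carbonyl turned away from the enolate oxygen, so the aldehyde adds to the enolate face remote from the benzyl group and C8 and C9 are set together as the (2R,3R) syn pair in aldolate 4. Oxidative work-up cleaves the B–O bond and releases 5.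

Step 2
Reactants: 5 (R)-4-benzyl-3-[(2R,3R)-3-(2-bromo-3,4,5-trimethoxyphenyl)-3-hydroxy-2-methylpropanoyl]-1,3-oxazolidin-2-one
Product: 6 methyl (2R,3R)-3-(2-bromo-3,4,5-trimethoxyphenyl)-3-hydroxy-2-methylpropanoate
Conditions: NaOMe (1.1 equiv), MeOH, CH2Cl2, 0 °C, 15 min; AcOH
Reagents that add atoms: sodium methoxide, C[O-].[Na+]
Why: Transesterification of the imide: methoxide attacks the more electrophilic exocyclic carbonyl and the oxazolidinone anion leaves. Low temperature and a short reaction time should prevent retro-aldol cleavage and epimerisation at C2, and the auxiliary is recovered.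

Step 3
Reactants: 6 methyl (2R,3R)-3-(2-bromo-3,4,5-trimethoxyphenyl)-3-hydroxy-2-methylpropanoate
Product: 7 methyl (2R,3R)-3-(2-bromo-3,4,5-trimethoxyphenyl)-3-(tert-butyldimethylsilyloxy)-2-methylpropanoate
Conditions: TBSOTf, 2,6-lutidine, CH2Cl2, −78 → 0 °C
Reagents that add atoms: tert-butyldimethylsilyl trifluoromethanesulfonate, CC(C)(C)[Si](C)(C)OS(=O)(=O)C(F)(F)F
Why: O-silylation of a hindered secondary benzylic alcohol with a silyl triflate and a hindered pyridine base; the C–O bond is untouched, so C9 keeps its configuration. The ether should withstand tBuLi at −78 °C and BF3·OEt2 at low temperature and is later removed by fluoride.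

Step 4
Reactants: 7 methyl (2R,3R)-3-(2-bromo-3,4,5-trimethoxyphenyl)-3-(tert-butyldimethylsilyloxy)-2-methylpropanoate
Product: 9 tert-butyl{[(1R,2S)-1-(2-bromo-3,4,5-trimethoxyphenyl)-2-methyl-3-(trimethylsilylmethyl)but-3-en-1-yl]oxy}dimethylsilane (fragment 1), via bis(silylmethyl) carbinol 8 (not isolated)
Conditions: Me3SiCH2MgCl (5 equiv), CeCl3 (5 equiv), THF, −78 °C → rt; aq. NH4Cl; SiO2, CH2Cl2, rt
Reagents that add atoms: (trimethylsilyl)methylmagnesium chloride, C[Si](C)(C)C[Mg]Cl
Why: Cerium-mediated double addition of the silylmethyl nucleophile to the ester gives the bis(β-silyl) carbinol 8; the weakly basic organocerium species should not enolise the α-stereocentre or the intermediate α-silyl ketone. Silica gel then induces Peterson elimination of Me3SiOH from one of the two equivalent arms, leaving the 2-substituted allylsilane; the aryl bromide and silyl ether are inert.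

Step 5
Reactants: 10 3,4,5-trimethoxyphenol
Product: 11 3,4,4,5-tetramethoxycyclohexa-2,5-dien-1-one (fragment 2)
Conditions: PhI(OAc)2, MeOH, 0 °C → rt
Reagents that add atoms: methanol, CO
Why: Oxidative dearomatisation of a para-alkoxyphenol: ligand exchange at iodine and loss of iodobenzene give a phenoxonium ion, which methanol captures at the para carbon that already bears a methoxy group. The substrate is symmetrical, so only one quinone monoketal can form.

Step 6
Reactants: 9 tert-butyl{[(1R,2S)-1-(2-bromo-3,4,5-trimethoxyphenyl)-2-methyl-3-(trimethylsilylmethyl)but-3-en-1-yl]oxy}dimethylsilane; 11 3,4,4,5-tetramethoxycyclohexa-2,5-dien-1-one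
Product: 15 (8S,9R)-9-(tert-butyldimethylsilyloxy)-2,3,3',4,5'-pentamethoxy-8-methyl-7-methylidene-6,7,8,9-tetrahydrospiro[benzo[7]annulene-5,1'-cyclohexa[2,5]dien]-4'-one, via aryllithium 12 (not isolated), via lithium alkoxide 13 (not isolated), via spiro ketal 14 (not isolated)
Conditions: 9, tBuLi (2.1 equiv), Et2O, −78 °C; 11, −78 → −40 °C; BF3·OEt2 (2.5 equiv), CH2Cl2, −78 → −30 °C; 5% aq. oxalic acid, THF, 0 °C → rt
Reagents that add atoms: water, O
Why: Proposed new method: bromine–lithium exchange with two equivalents of tBuLi gives aryllithium 12, which adds 1,2 to the only carbonyl group of 11 (the β-carbons carry methoxy groups, so conjugate addition is disfavoured, and there is no α-hydrogen to remove) and so forms the C4a–C5 bond in alkoxide 13. BF3·OEt2 then ionises the tertiary, doubly allylic and benzylic C5–O bond to a pentadienyl cation whose charge is shared by C5 and the methoxy-bearing carbons C3' and C5'; the allylsilane terminus (the future C6) attacks C5, the β-silyl cation at C7 loses Me3Si as Me3SiF to leave the exocyclic alkene of 14, and dilute aqueous acid finally hydrolyses the dimethyl ketal to the C4' ketone of 15. The closest known reaction types are the 1,2-addition of aryllithiums to quinone monoketals and the intramolecular Hosomi–Sakurai capture of tertiary allylic and benzylic cations; what is new is their combination at one quinone-derived carbon in a single flask. Ring B closes in a 7-endo-trig mode with respect to the allylsilane alkene, since both C6 and C7 become ring atoms, onto the central carbon of the pentadienyl cation. No stereocentre is formed, because C5 carries two constitutionally identical arms of ring C, and C8 and C9 are neither involved nor epimerisable under these conditions. The selectivity that is needed is capture at C5 and not at C3' or C5'; the tether secures it, because bonding to either methoxy-bearing carbon would demand a bridged nine-membered ring. Ionisation at C5 in preference to the secondary benzylic C9–O bond follows from the far greater stability of the doubly allylic cation at low temperature, and keeping 12 at −78 °C in ether until 11 is added suppresses O-to-C migration of the neighbouring silyl group (retro-Brook rearrangement). Capture of the cation by the C9 ether oxygen or by fluoride would be reversible, whereas C–C bond formation with loss of silicon is not, so the cyclisation should drain these equilibria.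

Step 7
Reactants: 15 (8S,9R)-9-(tert-butyldimethylsilyloxy)-2,3,3',4,5'-pentamethoxy-8-methyl-7-methylidene-6,7,8,9-tetrahydrospiro[benzo[7]annulene-5,1'-cyclohexa[2,5]dien]-4'-one
Product: 16 (7R,8S,9R)-9-(tert-butyldimethylsilyloxy)-2,3,3',4,5'-pentamethoxy-7,8-dimethyl-6,7,8,9-tetrahydrospiro[benzo[7]annulene-5,1'-cyclohexa[2,5]dien]-4'-one
Conditions: Mn(dpm)3 (10 mol %; dpm = 2,2,6,6-tetramethylheptane-3,5-dionate), PhSiH3 (1.1 equiv), tBuOOH, iPrOH, rt
Reagents that add atoms: none
Why: Mukaiyama-type hydrogen-atom-transfer hydrogenation: the manganese hydride gives a hydrogen atom to the unhindered terminal CH2, and the tertiary C7 radical should take the second hydrogen so that the new methyl group is equatorial on the ring B chair that also places 8-CH3 and the 9-silyloxy group equatorial (product-stability control), which is the trans-7,8 isomer (7R), opposite to the cis preference expected of surface hydrogenation. The 1,1-disubstituted alkene should react faster than ring C, whose β-carbons are hindered CH groups next to the spiro centre, and the silane is kept near one equivalent.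

Step 8
Reactants: 16 (7R,8S,9R)-9-(tert-butyldimethylsilyloxy)-2,3,3',4,5'-pentamethoxy-7,8-dimethyl-6,7,8,9-tetrahydrospiro[benzo[7]annulene-5,1'-cyclohexa[2,5]dien]-4'-one
Product: 17 (7R,8S,9R)-9-hydroxy-2,3,3',4,5'-pentamethoxy-7,8-dimethyl-6,7,8,9-tetrahydrospiro[benzo[7]annulene-5,1'-cyclohexa[2,5]dien]-4'-one
Conditions: HF·pyridine, pyridine, THF, 0 °C → rt
Reagents that add atoms: none
Why: Fluoride-induced cleavage of the Si–O bond, driven by the strength of the Si–F bond, under buffered and weakly acidic conditions. No free alkoxide (which could add to ring C) and no C9 cation should arise, and the C9–O bond is untouched, so the configuration is kept.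

Step 9
Reactants: 17 (7R,8S,9R)-9-hydroxy-2,3,3',4,5'-pentamethoxy-7,8-dimethyl-6,7,8,9-tetrahydrospiro[benzo[7]annulene-5,1'-cyclohexa[2,5]dien]-4'-one
Product: 18 (7R,8S,9R)-2,3,3',4,5'-pentamethoxy-7,8-dimethyl-4'-oxo-6,7,8,9-tetrahydrospiro[benzo[7]annulene-5,1'-cyclohexa[2,5]dien]-9-yl acetate
Conditions: Ac2O, pyridine, DMAP (cat.), CH2Cl2, 0 °C → rt
Reagents that add atoms: acetic anhydride, CC(=O)OC(C)=O
Why: DMAP-catalysed O-acylation through the N-acetylpyridinium ion; acylation occurs at oxygen, so C9 keeps its R configuration, and the dienone is inert to these conditions.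

## Compound list

1 | 2-bromo-3,4,5-trimethoxybenzaldehyde | COc1cc(C=O)c(Br)c(OC)c1OC | starting material
2 | (R)-4-benzyl-3-propanoyl-1,3-oxazolidin-2-one | CCC(=O)N1[C@H](Cc2ccccc2)COC1=O | starting material
3 | (R)-4-benzyl-3-[(Z)-1-(dibutylboranyloxy)prop-1-en-1-yl]-1,3-oxazolidin-2-one (Z-boron enolate) | C/C=C(\OB(CCCC)CCCC)N1[C@H](Cc2ccccc2)COC1=O | intermediate
4 | (R)-4-benzyl-3-[(2R,3R)-3-(2-bromo-3,4,5-trimethoxyphenyl)-3-(dibutylboranyloxy)-2-methylpropanoyl]-1,3-oxazolidin-2-one (boron aldolate) | O=C(N1[C@H](Cc2ccccc2)COC1=O)[C@H](C)[C@@H](OB(CCCC)CCCC)c1cc(OC)c(OC)c(OC)c1Br | intermediate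
5 | (R)-4-benzyl-3-[(2R,3R)-3-(2-bromo-3,4,5-trimethoxyphenyl)-3-hydroxy-2-methylpropanoyl]-1,3-oxazolidin-2-one | O=C(N1[C@H](Cc2ccccc2)COC1=O)[C@H](C)[C@@H](O)c1cc(OC)c(OC)c(OC)c1Br | intermediate
6 | methyl (2R,3R)-3-(2-bromo-3,4,5-trimethoxyphenyl)-3-hydroxy-2-methylpropanoate | COC(=O)[C@H](C)[C@@H](O)c1cc(OC)c(OC)c(OC)c1Br | intermediate
7 | methyl (2R,3R)-3-(2-bromo-3,4,5-trimethoxyphenyl)-3-(tert-butyldimethylsilyloxy)-2-methylpropanoate | COC(=O)[C@H](C)[C@@H](O[Si](C)(C)C(C)(C)C)c1cc(OC)c(OC)c(OC)c1Br | intermediate
8 | (3R,4R)-4-(2-bromo-3,4,5-trimethoxyphenyl)-4-(tert-butyldimethylsilyloxy)-3-methyl-1-(trimethylsilyl)-2-(trimethylsilylmethyl)butan-2-ol (bis(silylmethyl) carbinol) | C[Si](C)(C)CC(O)(C[Si](C)(C)C)[C@H](C)[C@@H](O[Si](C)(C)C(C)(C)C)c1cc(OC)c(OC)c(OC)c1Br | intermediate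
9 | tert-butyl{[(1R,2S)-1-(2-bromo-3,4,5-trimethoxyphenyl)-2-methyl-3-(trimethylsilylmethyl)but-3-en-1-yl]oxy}dimethylsilane (fragment 1) | C[Si](C)(C)CC(=C)[C@H](C)[C@@H](O[Si](C)(C)C(C)(C)C)c1cc(OC)c(OC)c(OC)c1Br | intermediate
10 | 3,4,5-trimethoxyphenol | COc1cc(O)cc(OC)c1OC | starting material
11 | 3,4,4,5-tetramethoxycyclohexa-2,5-dien-1-one (fragment 2) | COC1=CC(=O)C=C(OC)C1(OC)OC | intermediate
12 | {6-[(1R,2S)-1-(tert-butyldimethylsilyloxy)-2-methyl-3-(trimethylsilylmethyl)but-3-en-1-yl]-2,3,4-trimethoxyphenyl}lithium (aryllithium) | C[Si](C)(C)CC(=C)[C@H](C)[C@@H](O[Si](C)(C)C(C)(C)C)c1cc(OC)c(OC)c(OC)c1[Li] | intermediate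
13 | lithium 1-{6-[(1R,2S)-1-(tert-butyldimethylsilyloxy)-2-methyl-3-(trimethylsilylmethyl)but-3-en-1-yl]-2,3,4-trimethoxyphenyl}-3,4,4,5-tetramethoxycyclohexa-2,5-dien-1-olate (lithium alkoxide) | C[Si](C)(C)CC(=C)[C@H](C)[C@@H](O[Si](C)(C)C(C)(C)C)c1cc(OC)c(OC)c(OC)c1C1(O[Li])C=C(OC)C(OC)(OC)C(OC)=C1 | intermediate
14 | (8S,9R)-9-(tert-butyldimethylsilyloxy)-2,3,3',4,4',4',5'-heptamethoxy-8-methyl-7-methylidene-6,7,8,9-tetrahydrospiro[benzo[7]annulene-5,1'-cyclohexa[2,5]diene] (spiro ketal) | COC1=CC2(C=C(OC)C1(OC)OC)CC(=C)[C@H](C)[C@@H](O[Si](C)(C)C(C)(C)C)c1cc(OC)c(OC)c(OC)c12 | intermediate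
15 | (8S,9R)-9-(tert-butyldimethylsilyloxy)-2,3,3',4,5'-pentamethoxy-8-methyl-7-methylidene-6,7,8,9-tetrahydrospiro[benzo[7]annulene-5,1'-cyclohexa[2,5]dien]-4'-one | COC1=CC2(C=C(OC)C1=O)CC(=C)[C@H](C)[C@@H](O[Si](C)(C)C(C)(C)C)c1cc(OC)c(OC)c(OC)c12 | intermediate
16 | (7R,8S,9R)-9-(tert-butyldimethylsilyloxy)-2,3,3',4,5'-pentamethoxy-7,8-dimethyl-6,7,8,9-tetrahydrospiro[benzo[7]annulene-5,1'-cyclohexa[2,5]dien]-4'-one | COC1=CC2(C=C(OC)C1=O)C[C@@H](C)[C@H](C)[C@@H](O[Si](C)(C)C(C)(C)C)c1cc(OC)c(OC)c(OC)c12 | intermediate
17 | (7R,8S,9R)-9-hydroxy-2,3,3',4,5'-pentamethoxy-7,8-dimethyl-6,7,8,9-tetrahydrospiro[benzo[7]annulene-5,1'-cyclohexa[2,5]dien]-4'-one | COC1=CC2(C=C(OC)C1=O)C[C@@H](C)[C@H](C)[C@@H](O)c1cc(OC)c(OC)c(OC)c12 | intermediate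
18 | (7R,8S,9R)-2,3,3',4,5'-pentamethoxy-7,8-dimethyl-4'-oxo-6,7,8,9-tetrahydrospiro[benzo[7]annulene-5,1'-cyclohexa[2,5]dien]-9-yl acetate | COC1=CC2(C=C(OC)C1=O)C[C@@H](C)[C@H](C)[C@@H](OC(C)=O)c1cc(OC)c(OC)c(OC)c12 | target

## Step count and least certain steps

Total step count: 9. Longest linear sequence: 8 steps (steps 1–4 and 6–9, from 1 to 18); step 5 is a one-step branch.

**Step 6 (key step, proposed new method).** The most likely failure is that the seven-membered closure is outrun by other fates of the cation: O-demethylation of the methoxy-stabilised cation by fluoride or methoxide (an enone transposition of the Stork–Danheiser type), capture by external nucleophiles, or protodesilylation of the allylsilane by adventitious acid. In the first stage, slow addition of the doubly ortho-substituted aryllithium would leave time for O-to-C silyl migration. The fallback uses known reaction types only and sets out from 9. Suzuki–Miyaura coupling of 9 with purchased 2,6-dimethoxy-4-(4,4,5,5-tetramethyl-1,3,2-dioxaborolan-2-yl)phenol (Pd(OAc)2, SPhos, K3PO4, toluene–water, 80 °C) would give the biaryl phenol 4-{6-[(1R,2S)-1-(tert-butyldimethylsilyloxy)-2-methyl-3-(trimethylsilylmethyl)but-3-en-1-yl]-2,3,4-trimethoxyphenyl}-2,6-dimethoxyphenol F1. Oxidation of F1 with PhI(OAc)2 in (CF3)2CHOH–CH2Cl2 at −40 °C would generate the phenoxonium ion, whose para carbon (the future C5) is attacked by the tethered allylsilane. This dearomatising spirocyclisation of Hosomi–Sakurai type would give 15 directly, where the route is rejoined.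

**Step 7.** The most likely failure is loss of chemoselectivity: hydrogen-atom transfer to the β-carbons of the dienone (conjugate reduction of ring C), or β-scission of the C7 radical with cleavage of the C5–C6 bond, driven by aromatisation of ring C. A less selective delivery of the second hydrogen could also erode the trans selectivity. The fallback moves the reduction to the stage before the dienone exists and sets out from 14, which is isolated by working up step 6 without acid (Et3N, then aqueous NaHCO3). Under the same manganese hydride conditions 14 would give the saturated ketal (7R,8S,9R)-9-(tert-butyldimethylsilyloxy)-2,3,3',4,4',4',5'-heptamethoxy-7,8-dimethyl-6,7,8,9-tetrahydrospiro[benzo[7]annulene-5,1'-cyclohexa[2,5]diene] F2, in which ring C is neither an enone nor the precursor of a phenoxyl radical. Hydrolysis of F2 with dilute aqueous oxalic acid would return to the route at 16.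

**Step 4.** The most likely failure is incomplete second addition to the hindered α-branched ester, or protodesilylation during the acid-promoted elimination, which would leave a 2-methylallyl group in place of the allylsilane. The fallback sets out from 7. Me3SiCH2Li (2.2 equiv, pentane–THF, −78 → 0 °C) should stop at the ketone stage, protected as its enolate until work-up, and give the α-silyl ketone (3R,4R)-4-(2-bromo-3,4,5-trimethoxyphenyl)-4-(tert-butyldimethylsilyloxy)-3-methyl-1-(trimethylsilyl)butan-2-one F3. Methylenation of F3 with the titanium methylidene reagent Cp2Ti(μ-Cl)(μ-CH2)AlMe2 (THF–toluene, −40 → 0 °C) would then give 9 without any acidic elimination.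

**Step 2.** The most likely failure is retro-aldol cleavage or epimerisation at C2 under methoxide, or attack of an alkoxide on the ring carbonyl of the auxiliary. The fallback sets out from 5. Hydrolysis with LiOH–H2O2 (THF–water, 0 °C), in which hydroperoxide attacks only the exocyclic carbonyl, would give (2R,3R)-3-(2-bromo-3,4,5-trimethoxyphenyl)-3-hydroxy-2-methylpropanoic acid F4, and O-methylation of F4 with Me3SiCHN2 (toluene–MeOH, 0 °C) would return to the route at 6.

## Further compounds

F1 | step 6 | 4-{6-[(1R,2S)-1-(tert-butyldimethylsilyloxy)-2-methyl-3-(trimethylsilylmethyl)but-3-en-1-yl]-2,3,4-trimethoxyphenyl}-2,6-dimethoxyphenol | C[Si](C)(C)CC(=C)[C@H](C)[C@@H](O[Si](C)(C)C(C)(C)C)c1cc(OC)c(OC)c(OC)c1-c1cc(OC)c(O)c(OC)c1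
F2 | step 7 | (7R,8S,9R)-9-(tert-butyldimethylsilyloxy)-2,3,3',4,4',4',5'-heptamethoxy-7,8-dimethyl-6,7,8,9-tetrahydrospiro[benzo[7]annulene-5,1'-cyclohexa[2,5]diene] | COC1=CC2(C=C(OC)C1(OC)OC)C[C@@H](C)[C@H](C)[C@@H](O[Si](C)(C)C(C)(C)C)c1cc(OC)c(OC)c(OC)c12
F3 | step 4 | (3R,4R)-4-(2-bromo-3,4,5-trimethoxyphenyl)-4-(tert-butyldimethylsilyloxy)-3-methyl-1-(trimethylsilyl)butan-2-one | C[Si](C)(C)CC(=O)[C@H](C)[C@@H](O[Si](C)(C)C(C)(C)C)c1cc(OC)c(OC)c(OC)c1Br
F4 | step 2 | (2R,3R)-3-(2-bromo-3,4,5-trimethoxyphenyl)-3-hydroxy-2-methylpropanoic acid | OC(=O)[C@H](C)[C@@H](O)c1cc(OC)c(OC)c(OC)c1Br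
A1 | alternative 1 | dimethyl (7R,8S)-2,3,4-trimethoxy-7,8-dimethyl-9-oxo-6,7,8,9-tetrahydro-5H-benzo[7]annulene-5,5-dicarboxylate | COC(=O)C1(C(=O)OC)C[C@@H](C)[C@H](C)C(=O)c2cc(OC)c(OC)c(OC)c21
A2 | alternative 1 | dimethyl 2,3,4-trimethoxy-9-oxo-6,9-dihydro-5H-benzo[7]annulene-5,5-dicarboxylate | COC(=O)C1(C(=O)OC)CC=CC(=O)c2cc(OC)c(OC)c(OC)c21
A3 | alternative 2 | (7R,8R)-2,3,3',4,5'-pentamethoxy-7,8-dimethyl-6,7,8,9-tetrahydrospiro[benzo[7]annulene-5,1'-cyclohexa[2,5]dien]-4'-one | COC1=CC2(C=C(OC)C1=O)C[C@@H](C)[C@H](C)Cc1cc(OC)c(OC)c(OC)c12
A4 | alternative 2 | (7R,8R)-2,3,4-trimethoxy-7,8-dimethyl-6,7,8,9-tetrahydro-5H-benzo[7]annulene-5-carbaldehyde (C5 epimers) | O=CC1C[C@@H](C)[C@H](C)Cc2cc(OC)c(OC)c(OC)c21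
A5 | alternative 2 | 1,3,4-trimethoxybut-3-en-2-one | COCC(=O)C(OC)=COC
A6 | alternative 3 | allyl (7R,8S)-2,3,4-trimethoxy-7,8-dimethyl-5-oxo-6,7,8,9-tetrahydro-5H-benzo[7]annulene-9-carboxylate (C9 epimers) | O=C1C[C@@H](C)[C@H](C)C(C(=O)OCC=C)c2cc(OC)c(OC)c(OC)c21
A7 | alternative 3 | allyl (2S,3R)-2,3-dimethyl-5-oxocyclopentane-1-carboxylate (C1 epimers) | O=C1C[C@@H](C)[C@H](C)C1C(=O)OCC=C
A8 | alternative 3 | 3,4,5-trimethoxy-2-(trimethylsilyl)phenyl trifluoromethanesulfonate | COc1cc(OS(=O)(=O)C(F)(F)F)c([Si](C)(C)C)c(OC)c1OC
A9 | alternative 3 | 1,2-didehydro-3,4,5-trimethoxybenzene | COC1=C(OC)C(OC)=CC#C1
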